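**Retrosynthetic overview**

1. Target ⇐ oxidation of the oxepane carbinol and desilylation ⇐ (Z)-alkene ⇐ semireduction of an exocyclic allene ⇐ tertiary propargylic carbonate ⇐ fragment 1 (a hydroazulen-5-one) + the acetylide of fragment 2 (a 6-ethynyl-perhydro-1-benzoxepine).
2. Enabling feature: in the seven-membered carbocycle, the sp2 ring carbon that carries the exocyclic C=CH lies between the C(CH3)2 and the CH(CH3) ring carbons. Read as a ketone, these three atoms are a 1,1,3-trimethyl-2-oxyallyl cation; the other four ring atoms (CH2–CH2 and the two ring-fusion CH shared with the cyclopentane) are the diene of a 1-vinylcyclopentene.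
3. Key disconnection: a (4+3) cycloaddition makes the CH(CH3)–CH2 bond and the C(CH3)2–CH(ring fusion) bond at once. An allylic silyloxy centre on the cyclopentene (from a CBS reduction) controls the face, is relayed to the second ring-fusion centre, and is then turned into the tertiary carbinol.
4. Fragment 2: farnesol → (S)-nerolidol → bis-epoxide → allylsilane; one epoxide-opening cascade closes the oxepane (ring A) and then the cyclohexane (ring B).
5. Ring order: cyclopentene (bought) → seven-membered ring (step 5); oxepane → cyclohexane (step 17); the two bicycles are joined last (steps 20–22).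

Key step: step 5

Remark: the carbinol carbon created in step 20 and the allene axis created in step 21 are not controlled, because both elements disappear in steps 21 and 22; the compounds concerned are drawn without these descriptors.
Remark: the D-fructose-derived Shi ketone is taken to epoxidise trisubstituted alkenes in the (R,R) sense, as drawn.
Azulene locants are used for fragment 1 (C5 = ketone carbon, C4 = C(CH3)2, C6 = CH(CH3), C3a/C8a = ring fusion, C1 = oxygenated cyclopentane carbon). 1-Benzoxepine locants are used for fragment 2 (C2 = C(CH3)2, C3 = oxygenated carbon, C5a = angular methyl carbon, C6 = side-chain carbon, C7 = tertiary carbinol carbon).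

**Route**

Step 1
Reactants: 1 2-methylpentan-3-one
Product: 2 2-bromo-2-methylpentan-3-one
Conditions: Br2 (1.0 equiv), AcOH, 15 °C
Reagents that add atoms: bromine, BrBr
Why: Acid-catalysed α-bromination of a ketone runs through the more substituted enol, so bromine should enter at the isopropyl methine only (electrophilic α-halogenation; no stereocentre).

Step 2
Reactants: 3 2-bromocyclopent-2-en-1-one
Product: 4 (R)-2-bromocyclopent-2-en-1-ol
Conditions: (S)-2-methyl-CBS-oxazaborolidine (10 mol %), BH3·SMe2, THF, −20 °C
Reagents that add atoms: none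
Why: Corey–Bakshi–Shibata reduction in which the bromoalkenyl arm acts as the large group, so the (S)-oxazaborolidine–borane complex should deliver hydride to one carbonyl face and set the (R)-carbinol centre.

Step 3
Reactants: 4 (R)-2-bromocyclopent-2-en-1-ol
Product: 5 (R)-[(2-bromocyclopent-2-en-1-yl)oxy](tert-butyl)dimethylsilane
Conditions: TBSCl, imidazole, DMF, rt
Reagents that add atoms: tert-butyldimethylsilyl chloride, CC(C)(C)[Si](C)(C)Cl
Why: Silylation of a secondary allylic alcohol with a silyl chloride and imidazole; the bulky silyl ether is the later facial control element and the alkenyl bromide is untouched.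

Step 4
Reactants: 5 (R)-[(2-bromocyclopent-2-en-1-yl)oxy](tert-butyl)dimethylsilane
Product: 6 (R)-tert-butyl[(2-ethenylcyclopent-2-en-1-yl)oxy]dimethylsilane
Conditions: 4,4,5,5-tetramethyl-2-vinyl-1,3,2-dioxaborolane, Pd(dppf)Cl2 (5 mol %), Cs2CO3, dioxane/H2O, 80 °C
Reagents that add atoms: 4,4,5,5-tetramethyl-2-vinyl-1,3,2-dioxaborolane, C=CB1OC(C)(C)C(C)(C)O1
Why: Suzuki–Miyaura coupling of the cyclic alkenyl bromide with a vinylboronate proceeds with retention at sp2 carbon and does not touch the allylic stereocentre, giving the 1-vinylcycloalkene diene.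

Step 5
Reactants: 6 (R)-tert-butyl[(2-ethenylcyclopent-2-en-1-yl)oxy]dimethylsilane; 2 2-bromo-2-methylpentan-3-one
Product: 8 1-(tert-butyldimethylsilyloxy)-4,4,6-trimethyl-2,3,3a,4,6,7-hexahydroazulen-5(1H)-one (1-OSi cis to 3a-H; 6-H cis to 3a-H), via oxyallyl cation 7 (not isolated)
Conditions: Et3N (3 equiv), (CF3)2CHOH, 0 °C → rt, 2 (2.5 equiv) added over 4 h
Reagents that add atoms: none
Why: Et3N enolises 2 toward its CH2 group and the enolate ionises the tertiary C–Br bond to the 1,1,3-trimethyl-2-oxidoallyl cation 7 (hydrogen-bonded by the fluorinated alcohol), which adds across the s-cis diene of 6; the closest known reaction type is the base-mediated (4+3) cycloaddition of α-halo ketones with 1,3-dienes in fluorinated alcohols. The seven-membered ring is closed by an intermolecular, concerted but asynchronous (4+3) annulation, suprafacial on both partners, in which the CH(CH3) terminus bonds to the vinyl CH2 ahead of the C(CH3)2 terminus bonding to the ring CH of the cyclopentene. Regiochemistry, the selectivity the step needs most, should follow from the union of the two least hindered termini in the leading bond, reinforced by the largest HOMO coefficient of a 1-vinylcycloalkene lying on the vinyl CH2. The ring-fusion centre C3a is set by attack on the diene face anti to the allylic OTBS group, which sits pseudo-axial to avoid the vinyl group. The CH(CH3) centre C6 is set by the compact transition state of the W-shaped cation (methyl syn to oxygen), which places 6-H cis to 3a-H; this centre is α to the ketone and can be corrected by kinetic enolate protonation from the convex face if needed. The trisubstituted ring alkene left at C8=C8a is used in step 7 to set the second ring-fusion centre.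

Step 6
Reactants: 8 1-(tert-butyldimethylsilyloxy)-4,4,6-trimethyl-2,3,3a,4,6,7-hexahydroazulen-5(1H)-one
Product: 9 1-hydroxy-4,4,6-trimethyl-2,3,3a,4,6,7-hexahydroazulen-5(1H)-one (1-OH cis to 3a-H)
Conditions: Bu4NF, THF, 0 °C
Reagents that add atoms: none
Why: Fluoride-mediated desilylation frees the allylic alcohol needed to direct the next step; the ketone and the ring alkene are inert to Bu4NF at 0 °C.

Step 7
Reactants: 9 1-hydroxy-4,4,6-trimethyl-2,3,3a,4,6,7-hexahydroazulen-5(1H)-one
Product: 10 cis-fused 1-hydroxy-4,4,6-trimethyloctahydroazulen-5(1H)-one (1-OH, 3a-H, 6-H and 8a-H on one face)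
Conditions: H2 (1 atm), [Ir(cod)(PCy3)(py)]PF6 (5 mol %), CH2Cl2, rt
Reagents that add atoms: none
Why: Hydroxyl-directed homogeneous hydrogenation: the cationic iridium catalyst binds the allylic OH and delivers H2 to the trisubstituted alkene from that face (also the face away from the gem-dimethyl carbon), setting the second ring-fusion centre cis to the first.

Step 8
Reactants: 10 cis-fused 1-hydroxy-4,4,6-trimethyloctahydroazulen-5(1H)-one
Product: 11 cis-fused 4,4,6-trimethyloctahydroazulene-1,5-dione
Conditions: Dess–Martin periodinane, CH2Cl2, 0 °C → rt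
Reagents that add atoms: none
Why: Dess–Martin oxidation of the secondary alcohol under non-basic conditions, so the ring-fusion centre next to the new cyclopentanone should not epimerise.

Step 9
Reactants: 11 cis-fused 4,4,6-trimethyloctahydroazulene-1,5-dione
Product: 12 cis-fused 4,4,6-trimethyl-1-methylideneoctahydroazulen-5(1H)-one
Conditions: Zn, CH2Br2, TiCl4, THF/CH2Cl2, 0 °C → rt
Reagents that add atoms: dibromomethane, BrCBr
Why: Lombardo methylenation with the Zn/CH2Br2/TiCl4 reagent is non-basic and therefore keeps the epimerisable ring-fusion centre, and it should select the unhindered cyclopentanone over the ketone flanked by a quaternary and a tertiary carbon.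

Step 10
Reactants: 12 cis-fused 4,4,6-trimethyl-1-methylideneoctahydroazulen-5(1H)-one
Product: 13 cis-fused 1-hydroxy-1,4,4,6-tetramethyloctahydroazulen-5(1H)-one (1-OH cis to 3a-H and 8a-H)
Conditions: Co(acac)2 (20 mol %), PhSiH3, O2 (1 atm), THF/i-PrOH, rt
Reagents that add atoms: dioxygen, O=O
Why: Mukaiyama hydration: hydrogen-atom transfer to the CH2 terminus gives a tertiary radical that is trapped by O2 on the convex face (anti to the adjacent bond of the seven-membered ring), so the tertiary OH should end cis to the ring-fusion hydrogens and the methyl trans, while the hindered ketone is untouched.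

Step 11
Reactants: 13 cis-fused 1-hydroxy-1,4,4,6-tetramethyloctahydroazulen-5(1H)-one
Product: 14 cis-fused 1,4,4,6-tetramethyl-1-(triethylsilyloxy)octahydroazulen-5(1H)-one (fragment 1)
Conditions: TESOTf, 2,6-lutidine, CH2Cl2, −78 → 0 °C
Reagents that add atoms: triethylsilyl trifluoromethanesulfonate, CC[Si](CC)(CC)OS(=O)(=O)C(F)(F)F
Why: Silylation of the tertiary alcohol with a silyl triflate and a hindered pyridine base, so that no acidic OH interferes with the acetylide addition of step 20.

Step 12
Reactants: 15 (2E,6E)-farnesol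
Product: 16 (2S,3S)-2,3-epoxy-(6E)-farnesol
Conditions: Ti(OiPr)4 (10 mol %), L-(+)-diethyl tartrate (12 mol %), t-BuOOH, 4 Å MS, CH2Cl2, −20 °C
Reagents that add atoms: tert-butyl hydroperoxide, CC(C)(C)OO
Why: Sharpless asymmetric epoxidation of the allylic alcohol; L-(+)-diethyl tartrate gives the (2S,3S)-epoxide under reagent control and the two isolated trisubstituted alkenes do not react.

Step 13
Reactants: 16 (2S,3S)-2,3-epoxy-(6E)-farnesol
Product: 18 (3S,6E)-3,7,11-trimethyldodeca-1,6,10-trien-3-ol [(S)-(E)-nerolidol], via epoxy iodide 17 (not isolated)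
Conditions: PPh3, I2, imidazole, THF, 0 °C; then Zn dust, EtOH, 40 °C
Reagents that add atoms: none
Why: Appel iodination of the primary alcohol followed by zinc-mediated reductive opening of the 2,3-epoxy iodide (reductive β-elimination) gives the tertiary allylic alcohol; the C–O bond of the carbinol carbon is never broken, so its (S) configuration is that of the epoxide.

Step 14
Reactants: 18 (S)-(E)-nerolidol
Product: 19 (3S,6R,7R,10R)-6,7:10,11-diepoxy-3,7,11-trimethyldodec-1-en-3-ol
Conditions: D-fructose-derived Shi ketone (0.6 equiv), KHSO5 (as 2KHSO5·KHSO4·K2SO4), K2CO3, Bu4NHSO4, MeCN/CH2(OMe)2/aq. Na2B4O7 buffer, 0 °C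
Reagents that add atoms: potassium peroxymonosulfate, [K+].[O-]S(=O)(=O)OO
Why: Shi epoxidation converts both trisubstituted alkenes into epoxides under reagent control, while the monosubstituted vinyl group reacts far more slowly with the dioxirane.

Step 15
Reactants: 19 (3S,6R,7R,10R)-6,7:10,11-diepoxy-3,7,11-trimethyldodec-1-en-3-ol
Product: 20 (2E,4S,7R,8R,11R)-7,8:11,12-diepoxy-4,8,12-trimethyl-1-(triethylsilyl)tridec-2-en-4-ol
Conditions: allyltriethylsilane (4 equiv), second-generation Hoveyda–Grubbs catalyst RuCl2(H2IMes)(=CH-C6H4-2-OiPr) (10 mol %), CH2Cl2, 40 °C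
Reagents that add atoms: allyltriethylsilane, CC[Si](CC)(CC)CC=C
Why: Olefin cross-metathesis of the vinyl carbinol with an excess of allylsilane (epoxides are inert to the ruthenium carbene and the free allylic OH assists turnover) installs the allylsilane terminator, mainly as the E isomer.

Step 16
Reactants: 20 (2E,4S,7R,8R,11R)-7,8:11,12-diepoxy-4,8,12-trimethyl-1-(triethylsilyl)tridec-2-en-4-ol
Product: 21 4-O-triethylsilyl ether of 20
Conditions: TESCl, imidazole, DMAP (cat.), DMF, 40 °C
Reagents that add atoms: triethylsilyl chloride, CC[Si](CC)(CC)Cl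
Why: Silylation of the tertiary alcohol under Lewis-acid-free conditions, so that the epoxides stay closed and the oxygen cannot intercept the cation of step 17.

Step 17
Reactants: 21 4-O-triethylsilyl ether of 20
Product: 23 trans-fused 6-ethenyl-2,2,5a,7-tetramethyl-3,7-bis(triethylsilyloxy)decahydro-1-benzoxepine (5a-CH3 and 7-OSi axial on one face; 6-vinyl equatorial), via epoxonium triflate 22 (not isolated)
Conditions: TESOTf (0.3 equiv), 2,6-di-tert-butyl-4-methylpyridine (0.5 equiv), CH2Cl2, −78 °C
Reagents that add atoms: none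
Why: Lewis-acid-triggered epoxide-opening cascade (tandem oxa-/carbacyclisation): the silylated terminal epoxide is opened at its tertiary carbon by the oxygen of the neighbouring epoxide to give oxonium ion 22, which is opened with inversion at its methyl-bearing carbon by the allylsilane through a chair transition state, closing the oxepane (ring A) and the cyclohexane (ring B) trans-fused with the angular methyl axial, the vinyl group equatorial and the preset silyloxy centre axial, while the silyl cation released from the allylsilane regenerates the silyl triflate.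

Step 18
Reactants: 23 trans-fused 6-ethenyl-2,2,5a,7-tetramethyl-3,7-bis(triethylsilyloxy)decahydro-1-benzoxepine
Product: 24 trans-fused 2,2,5a,7-tetramethyl-3,7-bis(triethylsilyloxy)decahydro-1-benzoxepine-6-carbaldehyde
Conditions: O3, CH2Cl2, −78 °C; then PPh3, −78 °C → rt
Reagents that add atoms: ozone, [O-][O+]=O
Why: Ozonolysis with reductive work-up cleaves the only alkene to the aldehyde, whose α-centre keeps the favoured equatorial orientation; the silyl ethers are stable.

Step 19
Reactants: 24 trans-fused 2,2,5a,7-tetramethyl-3,7-bis(triethylsilyloxy)decahydro-1-benzoxepine-6-carbaldehyde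
Product: 25 trans-fused 6-ethynyl-2,2,5a,7-tetramethyl-3,7-bis(triethylsilyloxy)decahydro-1-benzoxepine (fragment 2)
Conditions: dimethyl (1-diazo-2-oxopropyl)phosphonate, K2CO3, MeOH, 0 °C → rt
Reagents that add atoms: dimethyl (1-diazo-2-oxopropyl)phosphonate, COP(=O)(OC)C(=[N+]=[N-])C(C)=O
Why: Seyferth–Gilbert homologation with the Ohira–Bestmann reagent converts the aldehyde into the terminal alkyne under mild carbonate conditions; any α-epimerisation returns the wanted equatorial isomer.

Step 20
Reactants: 25 fragment 2 alkyne; 14 fragment 1 ketone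
Product: 28 methyl carbonate of the tertiary propargylic alcohol that joins C5 of fragment 1 to the alkyne terminus of fragment 2, via lithium acetylide 26 (not isolated), via lithium alkoxide 27 (not isolated)
Conditions: n-BuLi, THF, −78 °C; 14, −78 → 0 °C; ClCO2Me, −78 °C → rt
Reagents that add atoms: methyl chloroformate, COC(=O)Cl
Why: 1,2-Addition of a lithium acetylide to the hindered ketone (a slim nucleophile of the kind that adds to 2,2,6-trisubstituted cycloalkanones) followed by O-acylation of the lithium alkoxide in the same flask; the new carbinol centre is not controlled and is erased in step 21.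

Step 21
Reactants: 28 tertiary propargylic methyl carbonate
Product: 29 exocyclic trisubstituted allene (azulen-5-ylidene=C=CH–benzoxepin-6-yl; tris-triethylsilyl ether)
Conditions: Pd2(dba)3·CHCl3 (5 mol %), PBu3 (20 mol %), HCO2NH4, THF, 40 °C
Reagents that add atoms: none
Why: Palladium-catalysed formate hydrogenolysis of a tertiary propargylic carbonate: SN2′-type oxidative addition, decarboxylation of formate and C–H reductive elimination at the alkyne terminus should give the allene, whose axial configuration is irrelevant.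

Step 22
Reactants: 29 exocyclic trisubstituted allene
Product: 30 (Z)-alkene, tris-triethylsilyl ether of 31
Conditions: 2-nitrobenzenesulfonyl hydrazide, Et3N, CH2Cl2, rt
Reagents that add atoms: none
Why: Diimide semireduction of an allene (concerted syn transfer of H2 to the less substituted distal π bond): this π bond lies in the plane of the two ring carbons that flank the allene, the CH(CH3) flank can turn its hydrogen into that plane whereas the C(CH3)2 flank always keeps a methyl there, so hydrogen should enter from the CH(CH3) side and leave the side chain cis to C(CH3)2, which is the required Z alkene.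

Step 23
Reactants: 30 (Z)-alkene tris-triethylsilyl ether
Product: 31 triol (the 3-hydroxy-oxepane analogue of the target)
Conditions: Bu4NF, THF, 50 °C
Reagents that add atoms: none
Why: Fluoride-mediated global desilylation of one secondary and two tertiary triethylsilyl ethers under non-acidic conditions, which avoids migration of the exocyclic alkene into the ring.

Step 24
Reactants: 31 triol
Product: 32 target CNP0157787.1
Conditions: Pr4N[RuO4] (5 mol %), N-methylmorpholine N-oxide, 4 Å MS, CH2Cl2, rt
Reagents that add atoms: none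
Why: Ley–Griffith oxidation of the only secondary alcohol to the oxepanone under neutral conditions; the two tertiary alcohols and the trisubstituted alkene do not react.

**Compound list**

1 | 2-methylpentan-3-one | CCC(=O)C(C)C | starting material
2 | 2-bromo-2-methylpentan-3-one | CCC(=O)C(C)(C)Br | intermediate
3 | 2-bromocyclopent-2-en-1-one | O=C1CCC=C1Br | starting material
4 | (R)-2-bromocyclopent-2-en-1-ol | BrC1=CCC[C@H]1O | intermediate
5 | (R)-[(2-bromocyclopent-2-en-1-yl)oxy](tert-butyl)dimethylsilane | BrC1=CCC[C@H]1O[Si](C)(C)C(C)(C)C | intermediate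
6 | (R)-tert-butyl[(2-ethenylcyclopent-2-en-1-yl)oxy]dimethylsilane | C=CC1=CCC[C@H]1O[Si](C)(C)C(C)(C)C | intermediate
7 | 1,1,3-trimethyl-2-oxidoallyl cation (methyl syn to oxygen) | C/C=C(\[O-])[C+](C)C | intermediate
8 | 1-(tert-butyldimethylsilyloxy)-4,4,6-trimethyl-2,3,3a,4,6,7-hexahydroazulen-5(1H)-one (1-OSi cis to 3a-H; 6-H cis to 3a-H) | C[C@H]1CC=C2[C@@H](CC[C@H]2O[Si](C)(C)C(C)(C)C)C(C)(C)C1=O | intermediate
9 | 1-hydroxy-4,4,6-trimethyl-2,3,3a,4,6,7-hexahydroazulen-5(1H)-one | C[C@H]1CC=C2[C@@H](CC[C@H]2O)C(C)(C)C1=O | intermediate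
10 | cis-fused 1-hydroxy-4,4,6-trimethyloctahydroazulen-5(1H)-one (1-OH, 3a-H, 6-H, 8a-H on one face) | C[C@H]1CC[C@@H]2[C@@H](CC[C@H]2O)C(C)(C)C1=O | intermediate
11 | cis-fused 4,4,6-trimethyloctahydroazulene-1,5-dione | C[C@H]1CC[C@@H]2[C@@H](CCC2=O)C(C)(C)C1=O | intermediate
12 | cis-fused 4,4,6-trimethyl-1-methylideneoctahydroazulen-5(1H)-one | C[C@H]1CC[C@@H]2[C@@H](CCC2=C)C(C)(C)C1=O | intermediate
13 | cis-fused 1-hydroxy-1,4,4,6-tetramethyloctahydroazulen-5(1H)-one (1-OH cis to 3a-H and 8a-H) | C[C@H]1CC[C@@H]2[C@@H](CC[C@@]2(C)O)C(C)(C)C1=O | intermediate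
14 | cis-fused 1,4,4,6-tetramethyl-1-(triethylsilyloxy)octahydroazulen-5(1H)-one (fragment 1) | C[C@H]1CC[C@@H]2[C@@H](CC[C@@]2(C)O[Si](CC)(CC)CC)C(C)(C)C1=O | intermediate
15 | (2E,6E)-farnesol | OC/C=C(\C)CC/C=C(\C)CCC=C(C)C | starting material
16 | (2S,3S)-2,3-epoxy-(6E)-farnesol | OC[C@@H]1O[C@@]1(C)CC/C=C(\C)CCC=C(C)C | intermediate
17 | 2,3-epoxy iodide derived from 16 | IC[C@@H]1O[C@@]1(C)CC/C=C(\C)CCC=C(C)C | intermediate
18 | (3S,6E)-3,7,11-trimethyldodeca-1,6,10-trien-3-ol [(S)-(E)-nerolidol] | C=C[C@@](C)(O)CC/C=C(\C)CCC=C(C)C | intermediate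
19 | (3S,6R,7R,10R)-6,7:10,11-diepoxy-3,7,11-trimethyldodec-1-en-3-ol | C=C[C@@](C)(O)CC[C@H]1O[C@]1(C)CC[C@H]1OC1(C)C | intermediate
20 | (2E,4S,7R,8R,11R)-7,8:11,12-diepoxy-4,8,12-trimethyl-1-(triethylsilyl)tridec-2-en-4-ol | CC[Si](CC)(CC)C/C=C/[C@@](C)(O)CC[C@H]1O[C@]1(C)CC[C@H]1OC1(C)C | intermediate
21 | 4-O-triethylsilyl ether of 20 | CC[Si](CC)(CC)C/C=C/[C@@](C)(O[Si](CC)(CC)CC)CC[C@H]1O[C@]1(C)CC[C@H]1OC1(C)C | intermediate
22 | bicyclic epoxonium triflate (2-oxoniabicyclo[4.1.0]heptane core) formed from 21 | CC[Si](CC)(CC)C/C=C/[C@@](C)(O[Si](CC)(CC)CC)CC[C@H]1[O+]2[C@]1(C)CC[C@@H](O[Si](CC)(CC)CC)C2(C)C.[O-]S(=O)(=O)C(F)(F)F | intermediate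
23 | trans-fused 6-ethenyl-2,2,5a,7-tetramethyl-3,7-bis(triethylsilyloxy)decahydro-1-benzoxepine | C=C[C@@H]1[C@@]2(C)CC[C@@H](O[Si](CC)(CC)CC)C(C)(C)O[C@@H]2CC[C@]1(C)O[Si](CC)(CC)CC | intermediate
24 | trans-fused 2,2,5a,7-tetramethyl-3,7-bis(triethylsilyloxy)decahydro-1-benzoxepine-6-carbaldehyde | O=C[C@@H]1[C@@]2(C)CC[C@@H](O[Si](CC)(CC)CC)C(C)(C)O[C@@H]2CC[C@]1(C)O[Si](CC)(CC)CC | intermediate
25 | trans-fused 6-ethynyl-2,2,5a,7-tetramethyl-3,7-bis(triethylsilyloxy)decahydro-1-benzoxepine (fragment 2) | C#C[C@@H]1[C@@]2(C)CC[C@@H](O[Si](CC)(CC)CC)C(C)(C)O[C@@H]2CC[C@]1(C)O[Si](CC)(CC)CC | intermediate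
26 | lithium acetylide of 25 | [Li]C#C[C@@H]1[C@@]2(C)CC[C@@H](O[Si](CC)(CC)CC)C(C)(C)O[C@@H]2CC[C@]1(C)O[Si](CC)(CC)CC | intermediate
27 | lithium alkoxide of the tertiary propargylic alcohol from 26 and 14 (carbinol centre not assigned) | C[C@H]1CC[C@@H]2[C@@H](CC[C@@]2(C)O[Si](CC)(CC)CC)C(C)(C)C1(O[Li])C#C[C@@H]1[C@@]2(C)CC[C@@H](O[Si](CC)(CC)CC)C(C)(C)O[C@@H]2CC[C@]1(C)O[Si](CC)(CC)CC | intermediate
28 | methyl carbonate of the tertiary propargylic alcohol (carbinol centre not assigned) | C[C@H]1CC[C@@H]2[C@@H](CC[C@@]2(C)O[Si](CC)(CC)CC)C(C)(C)C1(OC(=O)OC)C#C[C@@H]1[C@@]2(C)CC[C@@H](O[Si](CC)(CC)CC)C(C)(C)O[C@@H]2CC[C@]1(C)O[Si](CC)(CC)CC | intermediate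
29 | exocyclic trisubstituted allene (axis not assigned) | C[C@H]1CC[C@@H]2[C@@H](CC[C@@]2(C)O[Si](CC)(CC)CC)C(C)(C)C1=C=C[C@@H]1[C@@]2(C)CC[C@@H](O[Si](CC)(CC)CC)C(C)(C)O[C@@H]2CC[C@]1(C)O[Si](CC)(CC)CC | intermediate
30 | (Z)-alkene, tris-triethylsilyl ether of 31 | C[C@H]1CC[C@@H]2[C@@H](CC[C@@]2(C)O[Si](CC)(CC)CC)C(C)(C)/C1=C\C[C@@H]1[C@@]2(C)CC[C@@H](O[Si](CC)(CC)CC)C(C)(C)O[C@@H]2CC[C@]1(C)O[Si](CC)(CC)CC | intermediate
31 | triol (3-hydroxy-oxepane analogue of the target) | C[C@H]1CC[C@@H]2[C@@H](CC[C@@]2(C)O)C(C)(C)/C1=C\C[C@@H]1[C@@]2(C)CC[C@@H](O)C(C)(C)O[C@@H]2CC[C@]1(C)O | intermediate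
32 | target CNP0157787.1 | C[C@H]1CC[C@@H]2[C@@H](CC[C@@]2(C)O)C(C)(C)/C1=C\C[C@@H]1[C@@]2(C)CCC(=O)C(C)(C)O[C@@H]2CC[C@]1(C)O | target

**Step count and risks**

Total step count: 24.
Longest linear sequence: 15 steps (3 → 4 → 5 → 6 → 8 → 9 → 10 → 11 → 12 → 13 → 14 → 28 → 29 → 30 → 31 → 32).

Steps most likely to fail:

Step 5. What may go wrong: capture of the oxyallyl cation by the fluorinated alcohol and Favorskii-type collapse may outrun the cycloaddition with the non-cyclic diene, or the two regiochemical modes of addition may compete. The fallback changes how the three-carbon partner is generated and what it is; it sets out from 2 and 6 and comes back at 8. Ketone 2 is converted with LiN(i-Pr)2 and Me3SiCl (THF, −78 °C) into the (Z)-silyl enol ether F1. AgOTf in CH2Cl2/MeNO2 at −78 °C, in the presence of 6, abstracts bromide and gives the 2-(trimethylsilyloxy)allyl cation F2. This more electrophilic partner adds stepwise: the CH(CH3) terminus bonds first to the vinyl CH2, and the silyl enol ether then closes onto the allyl cation anti to the silyloxy group. Loss of the silyl group on work-up gives 8; the CH(CH3) centre is then set by kinetic protonation of the enolate from the convex face if needed.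

Step 22. What may go wrong: transfer of hydrogen from the C(CH3)2 flank, which would give the E alkene. The fallback installs the geometry by stereospecific inversion instead of approach control; it sets out from 29 and comes back at 30. The semireduction is run for conversion only and the (E)-alkene F3 is taken on. Epoxidation (mCPBA, NaHCO3, CH2Cl2) gives the spiro-epoxide F4. LiPPh2 (THF) opens it at its CH carbon with inversion to the β-hydroxy phosphine F5. P-Methylation (MeI) and syn-elimination of the phosphine oxide then deliver the inverted (Z)-alkene 30; the silyl ethers tolerate all three operations.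

Step 17. What may go wrong: the cation at the methyl-bearing carbon may be lost by elimination or a 1,2-shift, or the inner epoxide may be activated first, before the allylsilane closes ring B. The fallback uses a silyl enol ether as terminator, the π-nucleophile class for which this diepoxide cascade is established; it sets out from 19 and comes back at 24. Alcohol 19 is silylated (TESCl, imidazole, DMAP, DMF) to the tertiary silyl ether F6. Hydroboration–oxidation of the vinyl group (9-BBN, THF; then NaOH, H2O2) gives the primary alcohol F7. Oxidation (Pr4N[RuO4], N-methylmorpholine N-oxide) gives the β-silyloxy aldehyde F8, and TESCl/DBU (CH2Cl2) gives the silyl enol ether F9. Catalytic TESOTf with 2,6-di-tert-butyl-4-methylpyridine (CH2Cl2, −78 °C) then closes both rings with the enol silane as terminator and gives aldehyde 24 directly, so the ozonolysis is no longer needed.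

**Further compounds**

F1 | step 5 | (Z)-[(4-bromo-4-methylpent-2-en-3-yl)oxy]trimethylsilane | C/C=C(\O[Si](C)(C)C)C(C)(C)Br
F2 | step 5 | 1,1,3-trimethyl-2-(trimethylsilyloxy)allyl cation triflate | C/C=C(\O[Si](C)(C)C)[C+](C)C.[O-]S(=O)(=O)C(F)(F)F
F3 | step 22 | (E)-isomer of 30 | C[C@H]1CC[C@@H]2[C@@H](CC[C@@]2(C)O[Si](CC)(CC)CC)C(C)(C)/C1=C/C[C@@H]1[C@@]2(C)CC[C@@H](O[Si](CC)(CC)CC)C(C)(C)O[C@@H]2CC[C@]1(C)O[Si](CC)(CC)CC
F4 | step 22 | spiro-epoxide of F3 (trans-epoxide from the E alkene; face not assigned) | C[C@H]1CC[C@@H]2[C@@H](CC[C@@]2(C)O[Si](CC)(CC)CC)C(C)(C)C13OC3C[C@@H]1[C@@]2(C)CC[C@@H](O[Si](CC)(CC)CC)C(C)(C)O[C@@H]2CC[C@]1(C)O[Si](CC)(CC)CC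
F5 | step 22 | β-hydroxy diphenylphosphine from opening of F4 at its CH carbon | C[C@H]1CC[C@@H]2[C@@H](CC[C@@]2(C)O[Si](CC)(CC)CC)C(C)(C)C1(O)C(P(c3ccccc3)c3ccccc3)C[C@@H]1[C@@]2(C)CC[C@@H](O[Si](CC)(CC)CC)C(C)(C)O[C@@H]2CC[C@]1(C)O[Si](CC)(CC)CC
F6 | step 17 | 3-O-triethylsilyl ether of 19 | C=C[C@@](C)(O[Si](CC)(CC)CC)CC[C@H]1O[C@]1(C)CC[C@H]1OC1(C)C
F7 | step 17 | primary alcohol from hydroboration–oxidation of F6 | OCC[C@@](C)(O[Si](CC)(CC)CC)CC[C@H]1O[C@]1(C)CC[C@H]1OC1(C)C
F8 | step 17 | β-silyloxy aldehyde from F7 | O=CC[C@@](C)(O[Si](CC)(CC)CC)CC[C@H]1O[C@]1(C)CC[C@H]1OC1(C)C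
F9 | step 17 | triethylsilyl enol ether of F8 (E shown; E/Z mixture serves) | CC[Si](CC)(CC)O/C=C/[C@@](C)(O[Si](CC)(CC)CC)CC[C@H]1O[C@]1(C)CC[C@H]1OC1(C)C
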